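Retrosynthesis: the C2–H/C4=O pattern of ring C is traced back by a redox transposition to the isomeric 3-aryl-4-hydroxycoumarin (C2 lactone carbonyl, C4 enol). Ring C of that coumarin is then cut at C4–C4a and O1–C2.
Enabling feature: ring A is a phloroglucinol nucleus whose oxygens (O1, 5-O, 7-O) and free carbons (C4a, C6, C8) are each threefold equivalent. C2–C3–C4 with ring B on C3 is an arylmalonyl unit with two equivalent acyl carbons, so the two symmetric halves can join in only one way.
Ring B piece: the 4'-oxygen comes from formylation and Baeyer–Villiger oxidation of 2,5-dimethoxyphenylacetate, the prenyl group from a Williamson reaction, and the second acyl carbon from dimethyl carbonate.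
Forward order: rings A and B are bought and ring C is the only ring made (step 8). 5,7-O-Silylation, 4-O-methylation, hydride reduction at C2 with acid-induced loss of methanol, and desilylation then complete the isoflavone.
Stereochemistry: the target has no stereocentre and no configured double bond. The lactol carbon that arises in step 11 is racemic and becomes sp2 again in the same step.

Key step: step 8

Remark: phloroglucinol is taken in its anhydrous form (the dihydrate is dried by toluene azeotrope), because water would consume the ketene.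

Step 1
Reactants: 1 2-(2,5-dimethoxyphenyl)acetic acid
Product: 2 methyl 2-(2,5-dimethoxyphenyl)acetate
Conditions: MeOH, H2SO4 (cat.), reflux
Reagents that add atoms: methanol, CO
Why: Fischer esterification masks the acid so that the Lewis-acid formylation, the peracid oxidation and the later Claisen carboxylation all run on a neutral ester.

Step 2
Reactants: 2 methyl 2-(2,5-dimethoxyphenyl)acetate
Product: 3 methyl 2-(4-formyl-2,5-dimethoxyphenyl)acetate
Conditions: Cl2CHOMe (1.2 equiv), TiCl4 (2 equiv), CH2Cl2, −10 to 0 °C; ice-water quench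
Reagents that add atoms: dichloromethyl methyl ether, COC(Cl)Cl; water, O
Why: Rieche formylation of a 2,5-dimethoxyalkylbenzene should go to C4, the free position that is ortho to a methoxy group, para to the side chain and least hindered, as is known for 2,5-dimethoxytoluene.

Step 3
Reactants: 3 methyl 2-(4-formyl-2,5-dimethoxyphenyl)acetate
Product: 5 methyl 2-(4-hydroxy-2,5-dimethoxyphenyl)acetate, via aryl formate 4 (not isolated)
Conditions: mCPBA (1.3 equiv), CH2Cl2, 0 °C to rt; then MeOH, K2CO3 (0.1 equiv), rt, under N2
Reagents that add atoms: 3-chloroperoxybenzoic acid (mCPBA), O=C(OO)c1cccc(Cl)c1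
Why: In this Baeyer–Villiger (Dakin-type) oxidation the electron-rich aryl group migrates in the peracid adduct to give formate 4, which methanolysis cleaves while the methyl ester can only exchange with itself.

Step 4
Reactants: 5 methyl 2-(4-hydroxy-2,5-dimethoxyphenyl)acetate; 6 1-bromo-3-methylbut-2-ene (prenyl bromide)
Product: 7 methyl 2-[2,5-dimethoxy-4-(3-methylbut-2-enyloxy)phenyl]acetate
Conditions: 6 (1.2 equiv), K2CO3 (1.5 equiv), acetone, 45 °C, under N2
Reagents that add atoms: none
Why: Williamson etherification by SN2 attack of the phenoxide on the primary allylic bromide is expected, since K2CO3 is too weak to enolise the arylacetate and only oxygen is alkylated.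

Step 5
Reactants: 7 methyl 2-[2,5-dimethoxy-4-(3-methylbut-2-enyloxy)phenyl]acetate; 8 dimethyl carbonate
Product: 9 dimethyl 2-[2,5-dimethoxy-4-(3-methylbut-2-enyloxy)phenyl]propanedioate
Conditions: NaH (2.5 equiv), 8 (5 equiv), THF, 65 °C; AcOH quench
Reagents that add atoms: none
Why: The crossed Claisen condensation (C-methoxycarbonylation) of an arylacetate enolate with dimethyl carbonate is driven by deprotonation of the arylmalonate and runs far below the temperature at which an aryl prenyl ether rearranges.

Step 6
Reactants: 9 dimethyl 2-[2,5-dimethoxy-4-(3-methylbut-2-enyloxy)phenyl]propanedioate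
Product: 10 disodium 2-[2,5-dimethoxy-4-(3-methylbut-2-enyloxy)phenyl]propanedioate
Conditions: NaOH (2.05 equiv), MeOH/H2O, 45 °C; evaporate, toluene azeotrope, triturate with acetone
Reagents that add atoms: sodium hydroxide, [Na+].[OH-]
Why: Ordinary ester saponification is used, and isolation of the dianion instead of the free malonic acid avoids both decarboxylation and any contact of the prenyl ether with mineral acid.

Step 7
Reactants: 10 disodium 2-[2,5-dimethoxy-4-(3-methylbut-2-enyloxy)phenyl]propanedioate
Product: 12 2-[2,5-dimethoxy-4-(3-methylbut-2-enyloxy)phenyl]-3-oxoprop-2-enoyl chloride (aryl chlorocarbonyl ketene), via malonyl dichloride 11 (not isolated)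
Conditions: (COCl)2 (2.2 equiv), N,N-dimethylformamide (cat.), CH2Cl2, 0 °C to rt; filter, evaporate; 2,6-lutidine (1.0 equiv), THF, −20 °C; filter under argon, use the filtrate at once
Reagents that add atoms: oxalyl chloride, O=C(Cl)C(=O)Cl
Why: Sodium carboxylates and oxalyl chloride under Vilsmeier-type catalysis give acid chlorides with only NaCl, CO and CO2 beside them, so no HCl reaches the prenyl ether, and the C–H of 11, flanked by two acyl chlorides and an aryl group, is acidic enough for amine-induced dehydrochlorination to the conjugated ketene.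

Step 8
Reactants: 12 2-[2,5-dimethoxy-4-(3-methylbut-2-enyloxy)phenyl]-3-oxoprop-2-enoyl chloride; 13 phloroglucinol (benzene-1,3,5-triol)
Product: 14 3-[2,5-dimethoxy-4-(3-methylbut-2-enyloxy)phenyl]-4,5,7-trihydroxychromen-2-one
Conditions: 13 (3 equiv, anhydrous), 2,6-lutidine (1.5 equiv), THF (0.02 M), 12 added over 2 h at 0 °C, then 40 °C; aq. citric acid work-up
Reagents that add atoms: none
Why: The ketene carbon of 12 is captured by a hydroxyl of 13 (or directly by the ring carbon next to it) to give a malonyl half chloride, whose second acyl carbon, as the acid chloride or as the acyl ketene that lutidine regenerates from it, is attacked by the neighbouring nucleophilic site, so that C4–C4a and O1–C2 form in one flask and enolisation gives the 4-hydroxycoumarin. The closest known reaction type is the cyclocondensation of phenols and 1,3-dicarbonyl enols with (chlorocarbonyl)ketenes or activated malonates to 4-hydroxycoumarins and 4-hydroxy-2-pyranones. The one new ring, pyranone ring C, closes in a 6-exo-trig mode whichever bond forms last, because the attacked C=O lies outside the ring being made. No stereocentre is created. Regioselectivity is not required, since the three hydroxyls and three ring carbons of 13 are equivalent and the two acyl carbons of 12 lead to the same product whichever reacts first; what is required is a single annulation and C-acylation in preference to double O-acylation, which slow addition of 12 to excess 13 at high dilution, the deactivation of ring A by its new acyl group and the possible return of a diaryl malonate to the acyl ketene by base-induced loss of phenoxide (E1cB) should secure. Lutidine binds the HCl and the temperature stays below 50 °C, so the prenyl ether should be neither cleaved nor rearranged.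

Step 9
Reactants: 14 3-[2,5-dimethoxy-4-(3-methylbut-2-enyloxy)phenyl]-4,5,7-trihydroxychromen-2-one
Product: 16 5,7-bis(tert-butyldimethylsilyloxy)-3-[2,5-dimethoxy-4-(3-methylbut-2-enyloxy)phenyl]-4-hydroxychromen-2-one, via tris-silyl ether 15 (not isolated)
Conditions: TBSCl (3.5 equiv), imidazole (7 equiv), DMF, rt; then THF/H2O/AcOH, rt
Reagents that add atoms: tert-butyldimethylsilyl chloride (TBSCl), CC(C)(C)[Si](C)(C)Cl
Why: Standard chlorosilane/imidazole silylation covers all three hydroxyls, and the 4-O-silyl group, being a vinylogous silyl ester, is hydrolysed by dilute acetic acid that leaves aryl silyl ethers untouched.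

Step 10
Reactants: 16 5,7-bis(tert-butyldimethylsilyloxy)-3-[2,5-dimethoxy-4-(3-methylbut-2-enyloxy)phenyl]-4-hydroxychromen-2-one
Product: 17 5,7-bis(tert-butyldimethylsilyloxy)-3-[2,5-dimethoxy-4-(3-methylbut-2-enyloxy)phenyl]-4-methoxychromen-2-one
Conditions: Me2SO4 (1.1 equiv), K2CO3 (1.5 equiv), dry acetone, rt
Reagents that add atoms: dimethyl sulfate, COS(=O)(=O)OC
Why: O-Alkylation of the 4-hydroxycoumarin anion with the hard electrophile dimethyl sulfate in acetone is the usual way to 4-methoxy-3-arylcoumarins and 4-methoxy-2-pyranones, and in 16 the enol is the only acidic hydroxyl left, with no 5-OH hydrogen bond to divert attack to the lactone oxygen.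

Step 11
Reactants: 17 5,7-bis(tert-butyldimethylsilyloxy)-3-[2,5-dimethoxy-4-(3-methylbut-2-enyloxy)phenyl]-4-methoxychromen-2-one
Product: 19 5,7-bis(tert-butyldimethylsilyloxy)-3-[2,5-dimethoxy-4-(3-methylbut-2-enyloxy)phenyl]chromen-4-one, via lactol 18 (not isolated)
Conditions: i-Bu2AlH (1.1 equiv), CH2Cl2, −78 °C; aq. potassium sodium tartrate; then pyridinium p-toluenesulfonate (0.2 equiv), THF/H2O, rt
Reagents that add atoms: water, O
Why: Proposed new method: i-Bu2AlH should deliver one hydride to the lactone carbonyl C2 of the vinylogous carbonate 17 and the aluminium acetal should persist at −78 °C, giving lactol 18, which is the methyl enol ether of a 2-hydroxyisoflavanone; mild acid ionises it to the 4-methoxybenzopyrylium ion (an O-methylated chromone), water adds at C4 and methanol leaves, so the water lost from C2 is balanced by the water taken up at C4, the net change from 18 is loss of methanol alone and the carbonyl ends at C4; the closest known reaction types are the i-Bu2AlH reduction of coumarins to 2H-chromen-2-ols, the Stork–Danheiser reductive 1,3-carbonyl transposition of vinylogous esters and the hydrolysis of 4-alkoxybenzopyrylium salts to chromones.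

Step 12
Reactants: 19 5,7-bis(tert-butyldimethylsilyloxy)-3-[2,5-dimethoxy-4-(3-methylbut-2-enyloxy)phenyl]chromen-4-one
Product: 20 brandisianin A, 5,7-dihydroxy-3-[2,5-dimethoxy-4-(3-methylbut-2-enyloxy)phenyl]chromen-4-one
Conditions: Bu4NF (2.2 equiv), AcOH (2.4 equiv), THF, 0 °C
Reagents that add atoms: none
Why: Fluoride cleavage of aryl silyl ethers is fast at 0 °C, and the acetic acid buffer keeps the base-sensitive pyranone ring closed while the methyl and prenyl ethers are inert.

Compound list
1 | 2-(2,5-dimethoxyphenyl)acetic acid | COc1ccc(OC)c(CC(=O)O)c1 | starting material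
2 | methyl 2-(2,5-dimethoxyphenyl)acetate | COc1ccc(OC)c(CC(=O)OC)c1 | intermediate
3 | methyl 2-(4-formyl-2,5-dimethoxyphenyl)acetate | COC(=O)Cc1cc(OC)c(C=O)cc1OC | intermediate
4 | methyl 2-(4-formyloxy-2,5-dimethoxyphenyl)acetate | COC(=O)Cc1cc(OC)c(OC=O)cc1OC | intermediate
5 | methyl 2-(4-hydroxy-2,5-dimethoxyphenyl)acetate | COC(=O)Cc1cc(OC)c(O)cc1OC | intermediate
6 | 1-bromo-3-methylbut-2-ene (prenyl bromide) | CC(C)=CCBr | starting material
7 | methyl 2-[2,5-dimethoxy-4-(3-methylbut-2-enyloxy)phenyl]acetate | COC(=O)Cc1cc(OC)c(OCC=C(C)C)cc1OC | intermediate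
8 | dimethyl carbonate | COC(=O)OC | starting material
9 | dimethyl 2-[2,5-dimethoxy-4-(3-methylbut-2-enyloxy)phenyl]propanedioate | COC(=O)C(C(=O)OC)c1cc(OC)c(OCC=C(C)C)cc1OC | intermediate
10 | disodium 2-[2,5-dimethoxy-4-(3-methylbut-2-enyloxy)phenyl]propanedioate | [Na+].[Na+].[O-]C(=O)C(C(=O)[O-])c1cc(OC)c(OCC=C(C)C)cc1OC | intermediate
11 | 2-[2,5-dimethoxy-4-(3-methylbut-2-enyloxy)phenyl]propanedioyl dichloride | O=C(Cl)C(C(=O)Cl)c1cc(OC)c(OCC=C(C)C)cc1OC | intermediate
12 | 2-[2,5-dimethoxy-4-(3-methylbut-2-enyloxy)phenyl]-3-oxoprop-2-enoyl chloride | O=C=C(C(=O)Cl)c1cc(OC)c(OCC=C(C)C)cc1OC | intermediate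
13 | phloroglucinol (benzene-1,3,5-triol) | Oc1cc(O)cc(O)c1 | starting material
14 | 3-[2,5-dimethoxy-4-(3-methylbut-2-enyloxy)phenyl]-4,5,7-trihydroxychromen-2-one | O=c1oc2cc(O)cc(O)c2c(O)c1-c1cc(OC)c(OCC=C(C)C)cc1OC | intermediate
15 | 4,5,7-tris(tert-butyldimethylsilyloxy)-3-[2,5-dimethoxy-4-(3-methylbut-2-enyloxy)phenyl]chromen-2-one | O=c1oc2cc(O[Si](C)(C)C(C)(C)C)cc(O[Si](C)(C)C(C)(C)C)c2c(O[Si](C)(C)C(C)(C)C)c1-c1cc(OC)c(OCC=C(C)C)cc1OC | intermediate
16 | 5,7-bis(tert-butyldimethylsilyloxy)-3-[2,5-dimethoxy-4-(3-methylbut-2-enyloxy)phenyl]-4-hydroxychromen-2-one | O=c1oc2cc(O[Si](C)(C)C(C)(C)C)cc(O[Si](C)(C)C(C)(C)C)c2c(O)c1-c1cc(OC)c(OCC=C(C)C)cc1OC | intermediate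
17 | 5,7-bis(tert-butyldimethylsilyloxy)-3-[2,5-dimethoxy-4-(3-methylbut-2-enyloxy)phenyl]-4-methoxychromen-2-one | O=c1oc2cc(O[Si](C)(C)C(C)(C)C)cc(O[Si](C)(C)C(C)(C)C)c2c(OC)c1-c1cc(OC)c(OCC=C(C)C)cc1OC | intermediate
18 | 5,7-bis(tert-butyldimethylsilyloxy)-3-[2,5-dimethoxy-4-(3-methylbut-2-enyloxy)phenyl]-4-methoxy-2H-chromen-2-ol (racemic lactol) | OC1Oc2cc(O[Si](C)(C)C(C)(C)C)cc(O[Si](C)(C)C(C)(C)C)c2C(OC)=C1c1cc(OC)c(OCC=C(C)C)cc1OC | intermediate
19 | 5,7-bis(tert-butyldimethylsilyloxy)-3-[2,5-dimethoxy-4-(3-methylbut-2-enyloxy)phenyl]chromen-4-one | O=c1c(-c2cc(OC)c(OCC=C(C)C)cc2OC)coc2cc(O[Si](C)(C)C(C)(C)C)cc(O[Si](C)(C)C(C)(C)C)c12 | intermediate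
20 | brandisianin A | COc1cc(-c2coc3cc(O)cc(O)c3c2=O)c(OC)cc1OCC=C(C)C | target

Total step count: 12. Longest linear sequence: 12 steps (1 to 20); 6, 8 and 13 enter as bought compounds.

Steps most likely to fail

Step 11. The aluminium acetal may collapse early with ring opening and then be reduced further. Hydride may also be delivered in conjugate fashion to C4, or the electron-rich carbonyl may react too slowly. The fallback uses only known chemistry, sets out from 14 and comes back at 20. Hot aqueous-ethanolic NaOH under argon opens the lactone of the 3-aryl-4-hydroxycoumarin, and acidification in the cold decarboxylates the β-keto acid. This is the classical degradation of this compound class, and it gives the deoxybenzoin 2-[2,5-dimethoxy-4-(3-methylbut-2-enyloxy)phenyl]-1-(2,4,6-trihydroxyphenyl)ethanone F1. The lost carbon is put back at the aldehyde level with N,N-dimethylformamide dimethyl acetal in THF at 60 °C. The enaminone cyclises on dilute acid work-up to 20, as in the standard deoxybenzoin synthesis of isoflavones, and steps 9 to 12 are not needed.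

Step 8. The union may stop at O-acylation. Both acyl carbons may also be taken by two phenol molecules, the ketene may be lost to adventitious water with decarboxylation, or a second annulation may occur on ring A. The fallback closes ring C at C3–C4 instead, by the known Dieckmann-type condensation of O-(arylacetyl)salicylates. It sets out from 7 and comes back at 16.
- LiOH in aqueous THF turns 7 into 2-[2,5-dimethoxy-4-(3-methylbut-2-enyloxy)phenyl]acetic acid F2.
- Bought methyl 2,4,6-trihydroxybenzoate is silylated twice (TBSCl, imidazole, DMF). The third hydroxyl is held back by its hydrogen bond to the ester carbonyl, which gives methyl 2-hydroxy-4,6-bis(tert-butyldimethylsilyloxy)benzoate F3.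
- Carbodiimide esterification (N-ethyl-N'-(3-dimethylaminopropyl)carbodiimide, 4-(dimethylamino)pyridine, CH2Cl2) joins F2 and F3 to methyl 2-{2-[2,5-dimethoxy-4-(3-methylbut-2-enyloxy)phenyl]acetoxy}-4,6-bis(tert-butyldimethylsilyloxy)benzoate F4.
- LiN(SiMe3)2 in THF at −78 to 0 °C drives the ester enolate onto the neighbouring methyl ester to give 16 directly.

Step 10. The ambident anion may be alkylated at the lactone oxygen or at C3 because O4 is crowded. The base may also strip the 7-O-silyl group, and the freed phenoxide would then be methylated. The fallback forms the C4–OMe bond by exchange at carbon instead of the O–CH3 bond by alkylation. It sets out from 14 and comes back at 17. Trimethyl orthoformate and MeOH with catalytic camphorsulfonic acid at 40 °C effect a vinylogous Fischer esterification under thermodynamic control. Only the ketone-like C4 exchanges, and the phenols are inert. This gives 5,7-dihydroxy-3-[2,5-dimethoxy-4-(3-methylbut-2-enyloxy)phenyl]-4-methoxychromen-2-one F5. Silylation of its two phenols (TBSCl, imidazole, DMF) then gives 17.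

Further compounds
F1 | step 11 | 2-[2,5-dimethoxy-4-(3-methylbut-2-enyloxy)phenyl]-1-(2,4,6-trihydroxyphenyl)ethanone | O=C(Cc1cc(OC)c(OCC=C(C)C)cc1OC)c1c(O)cc(O)cc1O
F2 | step 8 | 2-[2,5-dimethoxy-4-(3-methylbut-2-enyloxy)phenyl]acetic acid | OC(=O)Cc1cc(OC)c(OCC=C(C)C)cc1OC
F3 | step 8 | methyl 2-hydroxy-4,6-bis(tert-butyldimethylsilyloxy)benzoate | COC(=O)c1c(O)cc(O[Si](C)(C)C(C)(C)C)cc1O[Si](C)(C)C(C)(C)C
F4 | step 8 | methyl 2-{2-[2,5-dimethoxy-4-(3-methylbut-2-enyloxy)phenyl]acetoxy}-4,6-bis(tert-butyldimethylsilyloxy)benzoate | COC(=O)c1c(OC(=O)Cc2cc(OC)c(OCC=C(C)C)cc2OC)cc(O[Si](C)(C)C(C)(C)C)cc1O[Si](C)(C)C(C)(C)C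
F5 | step 10 | 5,7-dihydroxy-3-[2,5-dimethoxy-4-(3-methylbut-2-enyloxy)phenyl]-4-methoxychromen-2-one | O=c1oc2cc(O)cc(O)c2c(OC)c1-c1cc(OC)c(OCC=C(C)C)cc1OC
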